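The central quinone ring is dissected into carbene carbon C1, alkenyl carbons C6 (indolyl) and C5 (prenyl), a chromium-bound CO (C4), and the two alkyne carbons of a 3-ethynylindole (C3, C2). One Dötz benzannulation forms C1–C2, C3–C4 and C4–C5 and closes this ring as a 4-methoxyphenol. It exploits the para C1/C4 oxygen pair. It also exploits C2 being the only non-carbonyl ring atom without a carbon substituent, so a terminal alkyne places H there and indolyl at C3. The precursor is an N-TIPS α-indolyl-β-prenylvinyl(methoxy)carbene pentacarbonylchromium complex. It and the alkyne both come from 3-acetylindole. C2–H is oxygenated afterwards via the quinone epoxide.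

Key step: step 6

Ring numbering used throughout: C1(=O), C2(OMe), C3(indol-3-yl), C4(=O), C5(prenyl), C6(indol-3-yl). TIPS = triisopropylsilyl; Tris = 2,4,6-triisopropylbenzenesulfonyl.

Assumption: the alkenyllithium, the acylchromate and the carbene complex are drawn with the prenyl-bearing chain trans to the metal-bearing carbon. This is the kinetic outcome of sulfonylhydrazone dianion fragmentation. Should the α-aryl alkenyllithium partly equilibrate, the mixture is carried on, because the benzannulation makes C5 an aromatic carbon and erases this geometry.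

Step 1
Reactants: 1 3-acetylindole
Product: 2 1-[1-(triisopropylsilyl)-1H-indol-3-yl]ethan-1-one
Conditions: NaH (1.1 equiv), THF, 0 °C; TIPSCl (1.1 equiv), 0 °C → rt
Reagents that add atoms: triisopropylsilyl chloride, CC(C)[Si](Cl)(C(C)C)C(C)C
Why: Standard N-silylation of the deprotonated 3-acylindole ends on nitrogen, and the bulky TIPS group later screens indole C2–H from alkyllithium bases while staying fluoride-labile.

Step 2
Reactants: 2 1-[1-(triisopropylsilyl)-1H-indol-3-yl]ethan-1-one
Product: 4 3-ethynyl-1-(triisopropylsilyl)-1H-indole, via enol diethyl phosphate 3 (not isolated)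
Conditions: LiN(iPr)2 (commercial solution, 1.1 equiv), THF, −78 °C; ClP(O)(OEt)2 (1.15 equiv), −78 °C → rt; added to LiN(iPr)2 (2.3 equiv), THF, −78 °C → rt; H2O
Reagents that add atoms: diethyl chlorophosphate, CCOP(=O)(Cl)OCC (its atoms stay only in intermediate 3)
Why: Negishi conversion of a methyl ketone into a terminal alkyne, in which kinetic deprotonation and O-phosphorylation give 3, excess amide base then removes a vinylic hydrogen with β-elimination of diethyl phosphate, and nothing in the sequence attacks the N–Si bond.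

Step 3
Reactants: 2 1-[1-(triisopropylsilyl)-1H-indol-3-yl]ethan-1-one
Product: 5 N'-{(1E)-1-[1-(triisopropylsilyl)-1H-indol-3-yl]ethylidene}-2,4,6-triisopropylbenzenesulfonohydrazide
Conditions: TrisNHNH2 (1.1 equiv), PPTS (5 mol %), 4 Å MS, THF, rt
Reagents that add atoms: 2,4,6-triisopropylbenzenesulfonyl hydrazide, CC(C)c1cc(C(C)C)c(S(=O)(=O)NN)c(C(C)C)c1
Why: Acid-catalysed hydrazone condensation of the unhindered methyl ketone proceeds at room temperature, where the heat-sensitive hydrazide and the N–Si bond both last, and the sulfonamide nitrogen settles anti to the indolyl group (E), that is syn to the methyl group to be deprotonated.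

Step 4
Reactants: 5 N'-{(1E)-1-[1-(triisopropylsilyl)-1H-indol-3-yl]ethylidene}-2,4,6-triisopropylbenzenesulfonohydrazide; 6 prenyl bromide (1-bromo-3-methylbut-2-ene)
Product: 8 N'-{(1E)-5-methyl-1-[1-(triisopropylsilyl)-1H-indol-3-yl]hex-4-en-1-ylidene}-2,4,6-triisopropylbenzenesulfonohydrazide, via dilithiated hydrazone 7 (not isolated)
Conditions: n-BuLi (2.1 equiv), THF, −78 °C; 6 (1.05 equiv), −78 → −60 °C; AcOH, −78 °C
Reagents that add atoms: n-butyllithium, [Li]CCCC (lithium in intermediate 7 only)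
Why: In this alkylation of a trisylhydrazone dianion, the carbon terminus of 7 is its most nucleophilic site and takes the allylic bromide once in SN2 fashion below the temperature of sulfinate loss, which avoids the over-alkylation of a methyl ketone enolate.

Step 5
Reactants: 8 N'-{(1E)-5-methyl-1-[1-(triisopropylsilyl)-1H-indol-3-yl]hex-4-en-1-ylidene}-2,4,6-triisopropylbenzenesulfonohydrazide; 9 chromium hexacarbonyl, Cr(CO)6
Product: 13 pentacarbonyl{(2E)-1-methoxy-6-methyl-2-[1-(triisopropylsilyl)-1H-indol-3-yl]hepta-2,5-dien-1-ylidene}chromium, via dilithiated hydrazone 10 (not isolated), via alkenyllithium 11 (not isolated), via lithium acylchromate 12 (not isolated)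
Conditions: n-BuLi (2.05 equiv), THF, −78 °C, then 0 °C until N2 evolution stops, recool to −78 °C; cannulate into Cr(CO)6 (1.1 equiv), THF, 0 °C → rt; evaporate; MeOTf (excess), CH2Cl2, 0 °C
Reagents that add atoms: methyl trifluoromethanesulfonate, COS(=O)(=O)C(F)(F)F; n-butyllithium, [Li]CCCC (lithium in intermediates 10–12 only)
Why: Shapiro reaction followed by the Fischer carbene synthesis, in which 10 loses sulfinate and N2 to give 11 with lithium on the former C=N carbon (only one α-carbon carries hydrogen, so the regiochemistry is unambiguous), 11 adds to a CO ligand of 9 to give 12 and hard O-methylation gives 13, while exactly two equivalents of base, a short stay at 0 °C and inverse addition to 9 keep the doubly allylic CH2 from quenching 11.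

Step 6
Reactants: 13 pentacarbonyl{(2E)-1-methoxy-6-methyl-2-[1-(triisopropylsilyl)-1H-indol-3-yl]hepta-2,5-dien-1-ylidene}chromium; 4 3-ethynyl-1-(triisopropylsilyl)-1H-indole
Product: 15 4-methoxy-6-(3-methylbut-2-en-1-yl)-2,5-bis[1-(triisopropylsilyl)-1H-indol-3-yl]phenol, via arene-Cr(CO)3 complex 14 (not isolated)
Conditions: 4 (1.5 equiv), degassed THF (0.05 M), 55 °C, argon; then air, Et2O, rt
Reagents that add atoms: none
Why: Thermal loss of a cis CO ligand from 13 lets 4 bind and insert into the Cr=C1 bond (C1–C2), giving an η1,η3-vinylcarbene whose chromium-bound carbon C3 takes up CO (C3–C4) to form a coordinated dienylketene C4=C3–C2=C1–C6=C5. The one ring formed, the central six-membered carbocycle, closes by 6π electrocyclisation of this dienylketene (C4–C5), and the cyclohexadienone tautomerises by moving the C5 hydrogen to oxygen, first giving 14, from which air removes the metal. The closest known reaction type is exactly this one, the Dötz benzannulation of α,β-disubstituted alkenyl(alkoxy)carbene chromium complexes with terminal aryl alkynes, the carbene class least prone to five-membered-ring side channels. No stereocentre is formed and the alkene geometry of 13 is erased when C5 becomes aromatic. The selectivity needed is the orientation of the alkyne: in the vinylcarbene the substituent on the central carbon C2 points at a CO ligand, so hydrogen takes that place and the bulky N-TIPS-indolyl group goes to C3, next to the future phenol carbon C4. The prenyl chain lies trans to C1 and away from chromium, so its alkene cannot chelate the metal or be cyclopropanated, and the TIPS groups keep both indole nitrogens away from the electrophilic carbene carbon.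

Step 7
Reactants: 15 4-methoxy-6-(3-methylbut-2-en-1-yl)-2,5-bis[1-(triisopropylsilyl)-1H-indol-3-yl]phenol
Product: 16 3-(3-methylbut-2-en-1-yl)-2,5-bis[1-(triisopropylsilyl)-1H-indol-3-yl]cyclohexa-2,5-diene-1,4-dione
Conditions: PhI(OAc)2 (1.1 equiv), MeCN/H2O 4:1, 0 °C
Reagents that add atoms: water, O
Why: In this oxidative demethylation of a 4-alkoxyphenol by a trivalent iodine reagent, ligand exchange at the phenol oxygen, attack of water at the para carbon C1 and loss of methanol from the hemiketal give the quinone under nearly neutral two-electron conditions, which are kinder to the N-silylindoles and the prenyl alkene than a strongly acidic one-electron oxidant.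

Step 8
Reactants: 16 3-(3-methylbut-2-en-1-yl)-2,5-bis[1-(triisopropylsilyl)-1H-indol-3-yl]cyclohexa-2,5-diene-1,4-dione
Product: 17 racemic cis-fused 3-(3-methylbut-2-en-1-yl)-1,4-bis[1-(triisopropylsilyl)-1H-indol-3-yl]-7-oxabicyclo[4.1.0]hept-3-ene-2,5-dione (the C2–C3 epoxide)
Conditions: 30 % H2O2 (1.5 equiv), Na2CO3, THF/H2O, 0 °C; extractive work-up, crude carried on
Reagents that add atoms: hydrogen peroxide, OO
Why: In this Weitz–Scheffer nucleophilic epoxidation (as for 2-methylnaphthoquinone and vitamin K1), hydroperoxide, a far better nucleophile and far weaker base than an alkoxide, adds to C2, the only quinone carbon bearing hydrogen, and closes on C3, so C2 is oxygenated without an external oxidant and without the strong base that would tautomerise a prenylquinone towards a chromenol or strip the N–Si bonds, and the two new stereocentres are necessarily cis at the ring fusion, racemic, and vanish in step 9.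

Step 9
Reactants: 17 racemic cis-fused 3-(3-methylbut-2-en-1-yl)-1,4-bis[1-(triisopropylsilyl)-1H-indol-3-yl]-7-oxabicyclo[4.1.0]hept-3-ene-2,5-dione
Product: 18 2-hydroxy-3,6-di(1H-indol-3-yl)-5-(3-methylbut-2-en-1-yl)cyclohexa-2,5-diene-1,4-dione
Conditions: Bu4NF (2.5 equiv), THF, 0 °C → rt; cold 0.5 M HCl work-up
Reagents that add atoms: none
Why: Fluoride cleavage of both N–Si bonds and the base-induced isomerisation of an α-hydrogen-bearing epoxyquinone to a 2-hydroxyquinone (the menadione oxide to phthiocol rearrangement) run in one flask, because the freed indole nitrogen pushes open the C3–O bond and loss of the C2 hydrogen gives the stabilised hydroxyquinone anion, and any material already desilylated or ring-opened in step 8 converges on the same product.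

Step 10
Reactants: 18 2-hydroxy-3,6-di(1H-indol-3-yl)-5-(3-methylbut-2-en-1-yl)cyclohexa-2,5-diene-1,4-dione
Product: 19 2-methoxy-3,6-di(1H-indol-3-yl)-5-(3-methylbut-2-en-1-yl)cyclohexa-2,5-diene-1,4-dione (CNP0506434.0)
Conditions: TMSCHN2 (1.2 equiv), toluene/MeOH 4:1, 0 °C
Reagents that add atoms: (trimethylsilyl)diazomethane, C[Si](C)(C)C=[N+]=[N-]
Why: In this diazoalkane O-methylation of a vinylogous carboxylic acid, only the hydroxyquinone O–H, far more acidic than the indole N–H, protonates the reagent, so the methyl group goes to the C2 oxygen under neutral conditions that leave the prenylquinone untouched.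

Compound list
1 | 3-acetylindole | CC(=O)c1c[nH]c2ccccc12 | starting material
2 | 1-[1-(triisopropylsilyl)-1H-indol-3-yl]ethan-1-one | CC(=O)c1cn([Si](C(C)C)(C(C)C)C(C)C)c2ccccc12 | intermediate
3 | diethyl 1-[1-(triisopropylsilyl)-1H-indol-3-yl]ethenyl phosphate (not isolated) | C=C(OP(=O)(OCC)OCC)c1cn([Si](C(C)C)(C(C)C)C(C)C)c2ccccc12 | intermediate
4 | 3-ethynyl-1-(triisopropylsilyl)-1H-indole | C#Cc1cn([Si](C(C)C)(C(C)C)C(C)C)c2ccccc12 | intermediate
5 | N'-{(1E)-1-[1-(triisopropylsilyl)-1H-indol-3-yl]ethylidene}-2,4,6-triisopropylbenzenesulfonohydrazide | C/C(=N\NS(=O)(=O)c1c(C(C)C)cc(C(C)C)cc1C(C)C)c1cn([Si](C(C)C)(C(C)C)C(C)C)c2ccccc12 | intermediate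
6 | prenyl bromide | CC(C)=CCBr | starting material
7 | C,N-dilithiated 5 (not isolated) | [Li]C/C(=N\N([Li])S(=O)(=O)c1c(C(C)C)cc(C(C)C)cc1C(C)C)c1cn([Si](C(C)C)(C(C)C)C(C)C)c2ccccc12 | intermediate
8 | N'-{(1E)-5-methyl-1-[1-(triisopropylsilyl)-1H-indol-3-yl]hex-4-en-1-ylidene}-2,4,6-triisopropylbenzenesulfonohydrazide | CC(C)=CCC/C(=N\NS(=O)(=O)c1c(C(C)C)cc(C(C)C)cc1C(C)C)c1cn([Si](C(C)C)(C(C)C)C(C)C)c2ccccc12 | intermediate
9 | chromium hexacarbonyl, Cr(CO)6 | O=C=[Cr](=C=O)(=C=O)(=C=O)(=C=O)=C=O | starting material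
10 | C,N-dilithiated 8 (not isolated) | [Li]C(CC=C(C)C)/C(=N\N([Li])S(=O)(=O)c1c(C(C)C)cc(C(C)C)cc1C(C)C)c1cn([Si](C(C)C)(C(C)C)C(C)C)c2ccccc12 | intermediate
11 | (1Z)-5-methyl-1-[1-(triisopropylsilyl)-1H-indol-3-yl]hexa-1,4-dien-1-yllithium (not isolated) | [Li]/C(=C/CC=C(C)C)c1cn([Si](C(C)C)(C(C)C)C(C)C)c2ccccc12 | intermediate
12 | lithium pentacarbonyl{(2E)-6-methyl-1-oxido-2-[1-(triisopropylsilyl)-1H-indol-3-yl]hepta-2,5-dien-1-ylidene}chromate (not isolated) | [Li+].[O-]C(=[Cr](=C=O)(=C=O)(=C=O)(=C=O)=C=O)/C(=C/CC=C(C)C)c1cn([Si](C(C)C)(C(C)C)C(C)C)c2ccccc12 | intermediate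
13 | pentacarbonyl{(2E)-1-methoxy-6-methyl-2-[1-(triisopropylsilyl)-1H-indol-3-yl]hepta-2,5-dien-1-ylidene}chromium | COC(=[Cr](=C=O)(=C=O)(=C=O)(=C=O)=C=O)/C(=C/CC=C(C)C)c1cn([Si](C(C)C)(C(C)C)C(C)C)c2ccccc12 | intermediate
14 | tricarbonyl(η6-15)chromium, metal on the new central ring (not isolated; π-complex written as its two parts) | COc1cc(-c2cn([Si](C(C)C)(C(C)C)C(C)C)c3ccccc23)c(O)c(CC=C(C)C)c1-c1cn([Si](C(C)C)(C(C)C)C(C)C)c2ccccc12.O=C=[Cr](=C=O)=C=O | intermediate
15 | 4-methoxy-6-(3-methylbut-2-en-1-yl)-2,5-bis[1-(triisopropylsilyl)-1H-indol-3-yl]phenol | COc1cc(-c2cn([Si](C(C)C)(C(C)C)C(C)C)c3ccccc23)c(O)c(CC=C(C)C)c1-c1cn([Si](C(C)C)(C(C)C)C(C)C)c2ccccc12 | intermediate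
16 | 3-(3-methylbut-2-en-1-yl)-2,5-bis[1-(triisopropylsilyl)-1H-indol-3-yl]cyclohexa-2,5-diene-1,4-dione | O=C1C=C(c2cn([Si](C(C)C)(C(C)C)C(C)C)c3ccccc23)C(=O)C(CC=C(C)C)=C1c1cn([Si](C(C)C)(C(C)C)C(C)C)c2ccccc12 | intermediate
17 | racemic cis-fused 3-(3-methylbut-2-en-1-yl)-1,4-bis[1-(triisopropylsilyl)-1H-indol-3-yl]-7-oxabicyclo[4.1.0]hept-3-ene-2,5-dione (one enantiomer drawn) | O=C1C(c2cn([Si](C(C)C)(C(C)C)C(C)C)c3ccccc23)=C(CC=C(C)C)C(=O)[C@@]2(c3cn([Si](C(C)C)(C(C)C)C(C)C)c4ccccc34)O[C@@H]12 | intermediate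
18 | 2-hydroxy-3,6-di(1H-indol-3-yl)-5-(3-methylbut-2-en-1-yl)cyclohexa-2,5-diene-1,4-dione | O=C1C(O)=C(c2c[nH]c3ccccc23)C(=O)C(CC=C(C)C)=C1c1c[nH]c2ccccc12 | intermediate
19 | 2-methoxy-3,6-di(1H-indol-3-yl)-5-(3-methylbut-2-en-1-yl)cyclohexa-2,5-diene-1,4-dione (no stereocentre) | COC1=C(c2c[nH]c3ccccc23)C(=O)C(CC=C(C)C)=C(c2c[nH]c3ccccc23)C1=O | target

Total step count: 10.
Longest linear sequence: 9 (steps 1, 3, 4, 5, 6, 7, 8, 9, 10). Step 2 branches off from 2.

Steps most likely to fail

1. Step 6.
- What may go wrong: after alkyne insertion, the crowded vinylcarbene may close without taking up CO or may take up a second alkyne. The carbene complex may also decay thermally before it reacts, and crowding at C5/C6 may slow the electrocyclisation.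
- Fallback (sets out from 8, returns at 19): a metal-free entry to the same kind of dienylketene by Moore–Liebeskind ring expansion.
- Commercial 3-bromo-1-(triisopropylsilyl)indole undergoes bromine–lithium exchange (t-BuLi, −78 °C) and adds to dimethyl squarate. This should give 4-hydroxy-2,3-dimethoxy-4-[1-(triisopropylsilyl)indol-3-yl]cyclobut-2-en-1-one F1.
- Catalytic HCl in CH2Cl2 removes methanol to give 3-methoxy-4-[1-(triisopropylsilyl)indol-3-yl]cyclobut-3-ene-1,2-dione F2.
- Alkenyllithium 11, made from 8 as in step 5, adds at −78 °C to the more electrophilic carbonyl, the one next to the methoxy-bearing carbon. This should give the 4-alkenyl-4-hydroxycyclobutenone F3.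
- Heating in toluene at 110 °C opens the four-membered ring, and 6π closure gives the bis-TIPS hydroquinone F4, which already carries the C2 methoxy group.
- Bu4NF gives the N–H hydroquinone F5, and Ag2O oxidises it to 19.

2. Step 5.
- What may go wrong: proton transfer from the doubly allylic CH2 to the alkenyllithium during the period at 0 °C needed for nitrogen loss. Capture by the sparingly soluble Cr(CO)6 may also be slow.
- Fallback (sets out from 2 and 6, returns at 15): the alkenyllithium is made at −78 °C by tin–lithium exchange, so it never sees 0 °C.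
- LiN(iPr)2 and 6 convert 2 into 5-methyl-1-[1-(triisopropylsilyl)indol-3-yl]hex-4-en-1-one F6.
- KN(SiMe3)2 and PhNTf2 give the (Z)-enol triflate F7.
- Me3SnSnMe3, Pd(PPh3)4 and LiCl give the (Z)-alkenyltrimethylstannane F8.
- MeLi at −78 °C gives the (1E)-alkenyllithium F9, which is trapped with 9 as the (2Z)-acylchromate F10 and methylated with MeOTf to the (2Z)-carbene complex F11, the geometric isomer of 13.
- F11 enters step 6 and should give the same phenol 15, because the geometry is lost on aromatisation.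

3. Step 8.
- What may go wrong: conjugate addition at C2 may be slow because the C3 indole donor lowers its electrophilicity. The N-silyl groups may be lost prematurely, which lowers it further. Excess peroxide may cleave the ring oxidatively.
- Fallback (sets out from 16, returns at 19): oxidative conjugate addition of methoxide in place of epoxidation.
- NaOMe in MeOH/THF under O2 at 0 °C adds methoxide to C2, and the hydroquinone anion is re-oxidised in the flask. This should give 2-methoxy-5-(3-methylbut-2-en-1-yl)-3,6-bis[1-(triisopropylsilyl)indol-3-yl]cyclohexa-2,5-diene-1,4-dione F12.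
- Bu4NF buffered with AcOH then gives 19, so steps 9 and 10 are skipped. Partial N–Si cleavage by methoxide does no harm, since fluoride treatment follows.

Further compounds
F1 | step 6 | 4-hydroxy-2,3-dimethoxy-4-[1-(triisopropylsilyl)-1H-indol-3-yl]cyclobut-2-en-1-one (racemic) | COC1=C(OC)C(O)(c2cn([Si](C(C)C)(C(C)C)C(C)C)c3ccccc23)C1=O
F2 | step 6 | 3-methoxy-4-[1-(triisopropylsilyl)-1H-indol-3-yl]cyclobut-3-ene-1,2-dione | COC1=C(c2cn([Si](C(C)C)(C(C)C)C(C)C)c3ccccc23)C(=O)C1=O
F3 | step 6 | 4-hydroxy-3-methoxy-4-{(1E)-5-methyl-1-[1-(triisopropylsilyl)-1H-indol-3-yl]hexa-1,4-dien-1-yl}-2-[1-(triisopropylsilyl)-1H-indol-3-yl]cyclobut-2-en-1-one (racemic) | COC1=C(c2cn([Si](C(C)C)(C(C)C)C(C)C)c3ccccc23)C(=O)C1(O)/C(=C/CC=C(C)C)c1cn([Si](C(C)C)(C(C)C)C(C)C)c2ccccc12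
F4 | step 6 | 2-methoxy-5-(3-methylbut-2-en-1-yl)-3,6-bis[1-(triisopropylsilyl)-1H-indol-3-yl]benzene-1,4-diol | COc1c(O)c(-c2cn([Si](C(C)C)(C(C)C)C(C)C)c3ccccc23)c(CC=C(C)C)c(O)c1-c1cn([Si](C(C)C)(C(C)C)C(C)C)c2ccccc12
F5 | step 6 | 2,5-di(1H-indol-3-yl)-3-methoxy-6-(3-methylbut-2-en-1-yl)benzene-1,4-diol | COc1c(O)c(-c2c[nH]c3ccccc23)c(CC=C(C)C)c(O)c1-c1c[nH]c2ccccc12
F6 | step 5 | 5-methyl-1-[1-(triisopropylsilyl)-1H-indol-3-yl]hex-4-en-1-one | CC(C)=CCCC(=O)c1cn([Si](C(C)C)(C(C)C)C(C)C)c2ccccc12
F7 | step 5 | (1Z)-5-methyl-1-[1-(triisopropylsilyl)-1H-indol-3-yl]hexa-1,4-dien-1-yl trifluoromethanesulfonate | O=S(=O)(O/C(=C\CC=C(C)C)c1cn([Si](C(C)C)(C(C)C)C(C)C)c2ccccc12)C(F)(F)F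
F8 | step 5 | trimethyl{(1Z)-5-methyl-1-[1-(triisopropylsilyl)-1H-indol-3-yl]hexa-1,4-dien-1-yl}stannane | C[Sn](C)(C)/C(=C\CC=C(C)C)c1cn([Si](C(C)C)(C(C)C)C(C)C)c2ccccc12
F9 | step 5 | (1E)-5-methyl-1-[1-(triisopropylsilyl)-1H-indol-3-yl]hexa-1,4-dien-1-yllithium | [Li]/C(=C\CC=C(C)C)c1cn([Si](C(C)C)(C(C)C)C(C)C)c2ccccc12
F10 | step 5 | lithium pentacarbonyl{(2Z)-6-methyl-1-oxido-2-[1-(triisopropylsilyl)-1H-indol-3-yl]hepta-2,5-dien-1-ylidene}chromate | [Li+].[O-]C(=[Cr](=C=O)(=C=O)(=C=O)(=C=O)=C=O)/C(=C\CC=C(C)C)c1cn([Si](C(C)C)(C(C)C)C(C)C)c2ccccc12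
F11 | step 5 | pentacarbonyl{(2Z)-1-methoxy-6-methyl-2-[1-(triisopropylsilyl)-1H-indol-3-yl]hepta-2,5-dien-1-ylidene}chromium | COC(=[Cr](=C=O)(=C=O)(=C=O)(=C=O)=C=O)/C(=C\CC=C(C)C)c1cn([Si](C(C)C)(C(C)C)C(C)C)c2ccccc12
F12 | step 8 | 2-methoxy-5-(3-methylbut-2-en-1-yl)-3,6-bis[1-(triisopropylsilyl)-1H-indol-3-yl]cyclohexa-2,5-diene-1,4-dione | COC1=C(c2cn([Si](C(C)C)(C(C)C)C(C)C)c3ccccc23)C(=O)C(CC=C(C)C)=C(c2cn([Si](C(C)C)(C(C)C)C(C)C)c3ccccc23)C1=O
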